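**Retrosynthetic overview**
1. Target 28 ⇐ 27 (acid removal of the tert-butyl ester and silyl ether) ⇐ 24 (B-alkyl Suzuki coupling of the C9 vinyl group with 3-bromofuran-2(5H)-one) ⇐ 21 (α-face methylation at C4) ⇐ 19 (removal of a temporary C1 carbonyl).
2. 19 ⇐ acyclic keto ester 17 by one base-mediated α,α′-annulation: C5–C10 closes ring B first (6-exo Michael addition, bromide lost), then C2–C3 closes ring A (6-endo Michael addition).
3. Enabling feature: C4 of ring A carries the carboxyl carbon C19, so C3–C4–C5 can be a 2-(bromomethyl)enoate (electrophilic at C5, then at C3); C2 and the quaternary C10 both sit on C1, so a temporary C1 ketone makes them the two α-carbons of one ketone.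
4. 17 ⇐ lactone 6: selenide opening at C12 (masked vinyl; C17 acid → CH2OTBS), double hydroboration (C5–OH, C1–OH), Morita–Baylis–Hillman reaction at C5, allylic bromination, oxidation at C1.
5. 6 ⇐ 5,6-dihydro-2H-pyran-2-one: rhodium-catalysed asymmetric conjugate addition sets C9 and trans-allylation sets C8; these two centres control C5 and C10 in the key step.

Key step: step 11

Remark: locants C1–C20 follow labdane numbering (ring A = C1–C5, C10; ring B = C5–C10; C18 methyl and C19 carboxyl on C4; C20 methyl on C10; C17 on C8; side chain C11–C16 on C9; β = the face of the C20 methyl).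
Remark: (Z)-but-2-en-2-ylboronic acid and 3-bromofuran-2(5H)-one are taken as commercial; the geometry of the butenyl group is of no consequence because C10 and C1 are re-formed later.

**Step 1**
Reactants: 1 5,6-dihydro-2H-pyran-2-one; 2 (Z)-but-2-en-2-ylboronic acid
Product: 3 (4S)-4-[(2E)-but-2-en-2-yl]oxan-2-one
Conditions: Rh(acac)(C2H4)2 (3 mol %), (S)-BINAP, dioxane/H2O (10:1), 100 °C
Reagents that add atoms: (Z)-but-2-en-2-ylboronic acid, C/C=C(\C)B(O)O
Why: Rhodium-catalysed asymmetric conjugate addition of an alkenylboronic acid to an unsaturated lactone (Hayashi–Miyaura reaction); the catalyst formed from Rh(acac)(C2H4)2 and (S)-BINAP should set C9 in the sense established for cyclic enones and this lactone, and the butenyl group is a masked 3-oxobutan-2-yl unit (C10, C20, C1, C2).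

**Step 2**
Reactants: 3 (4S)-4-[(2E)-but-2-en-2-yl]oxan-2-one; 4 allyl bromide
Product: 6 (3R,4S)-4-[(2E)-but-2-en-2-yl]-3-(prop-2-en-1-yl)oxan-2-one, via lithium enolate 5 (not isolated)
Conditions: LiN(i-Pr)2, THF, −78 °C; then allyl bromide, −78 → −40 °C
Reagents that add atoms: allyl bromide, C=CCBr
Why: Alkylation of the lactone enolate anti to the neighbouring C9 substituent (substrate control) should give the trans-3,4-disubstituted lactone and so sets C8.

**Step 3**
Reactants: 6 (3R,4S)-4-[(2E)-but-2-en-2-yl]-3-(prop-2-en-1-yl)oxan-2-one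
Product: 7 (2R,3S,4E)-4-methyl-3-[2-(phenylselanyl)ethyl]-2-(prop-2-en-1-yl)hex-4-enoic acid
Conditions: (PhSe)2, NaBH4, DMF, 110 °C; then aq. HCl
Reagents that add atoms: diphenyl diselenide (used as sodium benzeneselenolate), c1ccc(cc1)[Se][Se]c1ccccc1
Why: SN2 opening of the lactone at its O–CH2 carbon (C12) by the soft selenolate (alkyl–oxygen cleavage) frees C17 as the acid and stores the future C11=C12 vinyl group as a selenide without touching C8 or C9.

**Step 4**
Reactants: 7 (2R,3S,4E)-4-methyl-3-[2-(phenylselanyl)ethyl]-2-(prop-2-en-1-yl)hex-4-enoic acid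
Product: 8 (2R,3S,4E)-4-methyl-3-[2-(phenylselanyl)ethyl]-2-(prop-2-en-1-yl)hex-4-en-1-ol
Conditions: LiAlH4, THF, 0 °C → rt
Reagents that add atoms: none
Why: Hydride reduction of the carboxylic acid to the primary alcohol (C17), to which the selenide and the isolated alkenes are inert.

**Step 5**
Reactants: 8 (2R,3S,4E)-4-methyl-3-[2-(phenylselanyl)ethyl]-2-(prop-2-en-1-yl)hex-4-en-1-ol
Product: 9 tert-butyl(dimethyl){[(2R,3S,4E)-4-methyl-3-[2-(phenylselanyl)ethyl]-2-(prop-2-en-1-yl)hex-4-en-1-yl]oxy}silane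
Conditions: TBSCl, imidazole, DMF, rt
Reagents that add atoms: tert-butyldimethylsilyl chloride, CC(C)(C)[Si](C)(C)Cl
Why: Silylation of the primary alcohol protects C17–OH until the last step.

**Step 6**
Reactants: 9 tert-butyl(dimethyl){[(2R,3S,4E)-4-methyl-3-[2-(phenylselanyl)ethyl]-2-(prop-2-en-1-yl)hex-4-en-1-yl]oxy}silane
Product: 12 (4R,5S)-4-{[tert-butyl(dimethyl)silyl]oxymethyl}-5-ethenyl-6-methyloctane-1,7-diol, via bis(alkylborane) 10 (not isolated), via selenoxide diol 11 (not isolated)
Conditions: BH3·THF, THF, 0 °C → rt; then NaOH, 30% H2O2, 0 → 45 °C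
Reagents that add atoms: hydrogen peroxide, OO
Why: Anti-Markovnikov hydroboration–oxidation puts oxygen on terminal C5 and on the less substituted C1 while C11–C12 is still masked, and the same alkaline peroxide oxidizes selenium so that selenoxide syn-elimination unveils the vinyl group; the new centres at C1 and C10 form as a mixture that is of no consequence (C1 is oxidized in step 10, C10 is enolized in step 11).

**Step 7**
Reactants: 12 (4R,5S)-4-{[tert-butyl(dimethyl)silyl]oxymethyl}-5-ethenyl-6-methyloctane-1,7-diol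
Product: 13 (4R,5S)-4-{[tert-butyl(dimethyl)silyl]oxymethyl}-5-ethenyl-7-hydroxy-6-methyloctanal
Conditions: TEMPO (10 mol %), PhI(OAc)2, CH2Cl2, rt
Reagents that add atoms: none
Why: Nitroxyl-catalysed oxidation is selective for the primary alcohol (C5) over the secondary C1 alcohol.

**Step 8**
Reactants: 13 (4R,5S)-4-{[tert-butyl(dimethyl)silyl]oxymethyl}-5-ethenyl-7-hydroxy-6-methyloctanal; 14 tert-butyl acrylate
Product: 15 tert-butyl (6R,7S)-6-{[tert-butyl(dimethyl)silyl]oxymethyl}-7-ethenyl-3,9-dihydroxy-8-methyl-2-methylidenedecanoate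
Conditions: tert-butyl acrylate, DABCO, dioxane/H2O (1:1), rt
Reagents that add atoms: tert-butyl acrylate, C=CC(=O)OC(C)(C)C
Why: Morita–Baylis–Hillman reaction joins C5 to C4 and brings in C3, C4 and C19; the carbinol centre at C5 forms as a mixture and is destroyed in step 9.

**Step 9**
Reactants: 15 tert-butyl (6R,7S)-6-{[tert-butyl(dimethyl)silyl]oxymethyl}-7-ethenyl-3,9-dihydroxy-8-methyl-2-methylidenedecanoate
Product: 16 tert-butyl (2Z,6R,7S)-2-(bromomethyl)-6-{[tert-butyl(dimethyl)silyl]oxymethyl}-7-ethenyl-9-hydroxy-8-methyldec-2-enoate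
Conditions: NBS, Me2S, CH2Cl2, −20 → 0 °C
Reagents that add atoms: N-bromosuccinimide, BrN1C(=O)CCC1=O
Why: Corey–Kim-type bromination of the allylic alcohol with SN2′ transposition gives the conjugated (Z)-2-(bromomethyl)enoate (the more stable trisubstituted alkene), while the non-allylic C1 alcohol does not react in the absence of base.

**Step 10**
Reactants: 16 tert-butyl (2Z,6R,7S)-2-(bromomethyl)-6-{[tert-butyl(dimethyl)silyl]oxymethyl}-7-ethenyl-9-hydroxy-8-methyldec-2-enoate
Product: 17 tert-butyl (2Z,6R,7S)-2-(bromomethyl)-6-{[tert-butyl(dimethyl)silyl]oxymethyl}-7-ethenyl-8-methyl-9-oxodec-2-enoate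
Conditions: Dess–Martin periodinane, NaHCO3, CH2Cl2, 0 °C → rt
Reagents that add atoms: none
Why: Dess–Martin oxidation of the secondary alcohol gives the C1 methyl ketone under neutral conditions that leave the allylic bromide intact.

**Step 11**
Reactants: 17 tert-butyl (2Z,6R,7S)-2-(bromomethyl)-6-{[tert-butyl(dimethyl)silyl]oxymethyl}-7-ethenyl-8-methyl-9-oxodec-2-enoate
Product: 19 tert-butyl 6-{[tert-butyl(dimethyl)silyl]oxymethyl}-5-ethenyl-4a-methyl-4-oxodecahydronaphthalene-1-carboxylate (labdane locants: 1-oxo; 4α-ester; 5α-H; 8α-CH2OTBS; 9β-vinyl; 10β-CH3), via monocyclic acrylate 18 (not isolated)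
Conditions: KOt-Bu (2.2 equiv), THF/t-BuOH (10:1), 0.005 M, −40 → 0 °C; then aq. NH4Cl
Reagents that add atoms: none
Why: Proposed new method: KOt-Bu equilibrates the ketone enolates of 17; the more substituted C10 enolate adds to C5 of the (Z)-2-(bromomethyl)enoate (6-exo-trig Michael addition, ring B) and the ester enolate so formed expels bromide to give the α-substituted acrylate 18, whose methyl ketone can enolize only towards C2 and then adds to C3 (6-endo-trig Michael addition, ring A) to give 19 after protonation. The closest known reaction type is the α,α′-annulation of ketone enolates or enamines with 2-(bromomethyl)acrylates, combined with the intramolecular Michael addition of ketone enolates to enoates; here the two partners are tethered, so the same sequence folds the chain into the decalin. C10 and C5 are set in the first closure through a chair transition state with the C8 and C9 substituents equatorial and with the allylic C9–H and a C6–H bond eclipsing the enolate C10=C1 and the enoate C5=C4 (least A(1,3) strain), which places C1 and C4 equatorial and the C20 methyl axial and anti to H5, that is the trans-decalin with 10β-CH3 and 5α-H. C4 forms as an epimerizable centre (the equatorial ester is expected) and is fixed only in step 13. The step needs C10 to react before C2, which ring size secures (C2 could only close an eight- or ten-membered ring), and Michael addition to outrun 1,4-loss of HBr and intermolecular alkylation, which the more acidic ketone, the low temperature and the high dilution should favour.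

**Step 12**
Reactants: 19 tert-butyl 6-{[tert-butyl(dimethyl)silyl]oxymethyl}-5-ethenyl-4a-methyl-4-oxodecahydronaphthalene-1-carboxylate
Product: 21 tert-butyl 6-{[tert-butyl(dimethyl)silyl]oxymethyl}-5-ethenyl-4a-methyldecahydronaphthalene-1-carboxylate (labdane locants: 4α-ester; 5α-H; 8α-CH2OTBS; 9β-vinyl; 10β-CH3), via tosylhydrazone 20 (not isolated)
Conditions: TsNHNH2, EtOH, 70 °C; then catecholborane, CHCl3, 0 °C → rt; then NaOAc·3H2O, reflux
Reagents that add atoms: none
Why: Reduction of the tosylhydrazone with catecholborane (Caglioti-type deoxygenation) removes the temporary C1 carbonyl under conditions that spare the tert-butyl ester, the silyl ether and the vinyl group.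

**Step 13**
Reactants: 21 tert-butyl 6-{[tert-butyl(dimethyl)silyl]oxymethyl}-5-ethenyl-4a-methyldecahydronaphthalene-1-carboxylate; 22 methyl iodide
Product: 24 tert-butyl 6-{[tert-butyl(dimethyl)silyl]oxymethyl}-5-ethenyl-1,4a-dimethyldecahydronaphthalene-1-carboxylate (labdane locants: 4α-CH3; 4β-ester; 5α-H; 8α-CH2OTBS; 9β-vinyl; 10β-CH3), via lithium ester enolate 23 (not isolated)
Conditions: LiN(i-Pr)2, THF, −78 → −40 °C; then MeI, DMPU, −78 → 0 °C
Reagents that add atoms: methyl iodide, CI
Why: Alkylation of the exocyclic ester enolate, with methyl iodide entering from the α (equatorial) face opposite the axial C20 methyl, should give the 4α-methyl, 4β-(axial) ester quaternary centre, the sense known for C4 ester enolates of 10-methyl trans-decalins.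

**Step 14**
Reactants: 24 tert-butyl 6-{[tert-butyl(dimethyl)silyl]oxymethyl}-5-ethenyl-1,4a-dimethyldecahydronaphthalene-1-carboxylate; 25 3-bromofuran-2(5H)-one
Product: 27 tert-butyl 6-{[tert-butyl(dimethyl)silyl]oxymethyl}-1,4a-dimethyl-5-[2-(2-oxo-2,5-dihydrofuran-3-yl)ethyl]decahydronaphthalene-1-carboxylate (stereochemistry as in 24), via B-alkyl-9-BBN adduct 26 (not isolated)
Conditions: 9-BBN, THF, rt → 50 °C; then 3-bromofuran-2(5H)-one, Pd(dppf)Cl2 (5 mol %), AsPh3, Cs2CO3, DMF/H2O, rt
Reagents that add atoms: 3-bromofuran-2(5H)-one, O=C1OCC=C1Br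
Why: Anti-Markovnikov hydroboration of the vinyl group followed by palladium-catalysed B-alkyl Suzuki–Miyaura coupling with the α-bromobutenolide forms C12–C13 and installs the butenolide with its double bond already in the ring.

**Step 15**
Reactants: 27 tert-butyl 6-{[tert-butyl(dimethyl)silyl]oxymethyl}-1,4a-dimethyl-5-[2-(2-oxo-2,5-dihydrofuran-3-yl)ethyl]decahydronaphthalene-1-carboxylate
Product: 28 (1S,4aR,5S,6R,8aR)-6-(hydroxymethyl)-1,4a-dimethyl-5-[2-(2-oxo-2,5-dihydrofuran-3-yl)ethyl]decahydronaphthalene-1-carboxylic acid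
Conditions: TFA/CH2Cl2/H2O (10:10:1), 0 °C → rt; then aq. NaHCO3/MeOH wash, acidify
Reagents that add atoms: none
Why: Acidolysis cleaves the tert-butyl ester (alkyl–oxygen cleavage, so the hindered axial carboxyl is no obstacle) and the primary silyl ether in one operation, and the butenolide tolerates acid.

**Compound list**
1 | 5,6-dihydro-2H-pyran-2-one | O=C1C=CCCO1 | starting material
2 | (Z)-but-2-en-2-ylboronic acid | C/C=C(\C)B(O)O | starting material
3 | (4S)-4-[(2E)-but-2-en-2-yl]oxan-2-one | O=C1C[C@@H](/C(C)=C/C)CCO1 | intermediate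
4 | allyl bromide | C=CCBr | starting material
5 | lithium enolate of 3 | [Li+].[O-]C1=C[C@@H](/C(C)=C/C)CCO1 | intermediate
6 | (3R,4S)-4-[(2E)-but-2-en-2-yl]-3-(prop-2-en-1-yl)oxan-2-one (trans) | O=C1[C@H](CC=C)[C@@H](/C(C)=C/C)CCO1 | intermediate
7 | (2R,3S,4E)-4-methyl-3-[2-(phenylselanyl)ethyl]-2-(prop-2-en-1-yl)hex-4-enoic acid | OC(=O)[C@H](CC=C)[C@@H](/C(C)=C/C)CC[Se]c1ccccc1 | intermediate
8 | (2R,3S,4E)-4-methyl-3-[2-(phenylselanyl)ethyl]-2-(prop-2-en-1-yl)hex-4-en-1-ol | OC[C@H](CC=C)[C@@H](/C(C)=C/C)CC[Se]c1ccccc1 | intermediate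
9 | TBS ether of 8 | CC(C)(C)[Si](C)(C)OC[C@H](CC=C)[C@@H](/C(C)=C/C)CC[Se]c1ccccc1 | intermediate
10 | bis(alkylborane) from 9 (boron on C5 and C1, drawn as RBH2; C1 and C10 mixed) | CC(B)C(C)[C@@H](CC[Se]c1ccccc1)[C@H](CO[Si](C)(C)C(C)(C)C)CCCB | intermediate
11 | selenoxide diol (C1 and C10 mixed) | CC(O)C(C)[C@@H](CC[Se](=O)c1ccccc1)[C@H](CO[Si](C)(C)C(C)(C)C)CCCO | intermediate
12 | (4R,5S)-4-{[tert-butyl(dimethyl)silyl]oxymethyl}-5-ethenyl-6-methyloctane-1,7-diol (C6 and C7 mixed) | CC(O)C(C)[C@@H](C=C)[C@H](CO[Si](C)(C)C(C)(C)C)CCCO | intermediate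
13 | (4R,5S)-4-{[tert-butyl(dimethyl)silyl]oxymethyl}-5-ethenyl-7-hydroxy-6-methyloctanal | CC(O)C(C)[C@@H](C=C)[C@H](CO[Si](C)(C)C(C)(C)C)CCC=O | intermediate
14 | tert-butyl acrylate | C=CC(=O)OC(C)(C)C | starting material
15 | tert-butyl (6R,7S)-6-{[tert-butyl(dimethyl)silyl]oxymethyl}-7-ethenyl-3,9-dihydroxy-8-methyl-2-methylidenedecanoate | CC(O)C(C)[C@@H](C=C)[C@H](CO[Si](C)(C)C(C)(C)C)CCC(O)C(=C)C(=O)OC(C)(C)C | intermediate
16 | tert-butyl (2Z,6R,7S)-2-(bromomethyl)-6-{[tert-butyl(dimethyl)silyl]oxymethyl}-7-ethenyl-9-hydroxy-8-methyldec-2-enoate | CC(O)C(C)[C@@H](C=C)[C@H](CO[Si](C)(C)C(C)(C)C)CC/C=C(\CBr)C(=O)OC(C)(C)C | intermediate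
17 | tert-butyl (2Z,6R,7S)-2-(bromomethyl)-6-{[tert-butyl(dimethyl)silyl]oxymethyl}-7-ethenyl-8-methyl-9-oxodec-2-enoate (C8 mixed) | CC(=O)C(C)[C@@H](C=C)[C@H](CO[Si](C)(C)C(C)(C)C)CC/C=C(\CBr)C(=O)OC(C)(C)C | intermediate
18 | tert-butyl 2-{2-acetyl-4-[(tert-butyldimethylsilyloxy)methyl]-3-ethenyl-2-methylcyclohexyl}prop-2-enoate (ring B; acetyl equatorial, C20 methyl axial β, 5α-H, 8α-CH2OTBS, 9β-vinyl) | C[C@]1(C(C)=O)[C@H](C(=C)C(=O)OC(C)(C)C)CC[C@@H](CO[Si](C)(C)C(C)(C)C)[C@@H]1C=C | intermediate
19 | trans-decalin keto ester (1-oxo, 4α-CO2t-Bu, 5α-H, 8α-CH2OTBS, 9β-vinyl, 10β-CH3) | C[C@]12C(=O)CC[C@@H](C(=O)OC(C)(C)C)[C@@H]1CC[C@@H](CO[Si](C)(C)C(C)(C)C)[C@@H]2C=C | intermediate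
20 | tosylhydrazone of 19 | C[C@]12C(=NNS(=O)(=O)c3ccc(C)cc3)CC[C@@H](C(=O)OC(C)(C)C)[C@@H]1CC[C@@H](CO[Si](C)(C)C(C)(C)C)[C@@H]2C=C | intermediate
21 | trans-decalin ester (4α-CO2t-Bu, 5α-H, 8α-CH2OTBS, 9β-vinyl, 10β-CH3) | C[C@]12CCC[C@@H](C(=O)OC(C)(C)C)[C@@H]1CC[C@@H](CO[Si](C)(C)C(C)(C)C)[C@@H]2C=C | intermediate
22 | methyl iodide | CI | starting material
23 | lithium ester enolate of 21 | [Li+].C[C@]12CCCC(=C([O-])OC(C)(C)C)[C@@H]1CC[C@@H](CO[Si](C)(C)C(C)(C)C)[C@@H]2C=C | intermediate
24 | trans-decalin ester with quaternary C4 (4α-CH3, 4β-CO2t-Bu, 5α-H, 8α-CH2OTBS, 9β-vinyl, 10β-CH3) | C[C@]12CCC[C@](C)(C(=O)OC(C)(C)C)[C@@H]1CC[C@@H](CO[Si](C)(C)C(C)(C)C)[C@@H]2C=C | intermediate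
25 | 3-bromofuran-2(5H)-one | O=C1OCC=C1Br | starting material
26 | B-alkyl-9-BBN adduct of 24 (boron on C12) | C[C@]12CCC[C@](C)(C(=O)OC(C)(C)C)[C@@H]1CC[C@@H](CO[Si](C)(C)C(C)(C)C)[C@@H]2CCB1C2CCCC1CCC2 | intermediate
27 | protected target (C19 tert-butyl ester, C17 TBS ether) | C[C@]12CCC[C@](C)(C(=O)OC(C)(C)C)[C@@H]1CC[C@@H](CO[Si](C)(C)C(C)(C)C)[C@@H]2CCC1=CCOC1=O | intermediate
28 | (1S,4aR,5S,6R,8aR)-6-(hydroxymethyl)-1,4a-dimethyl-5-[2-(2-oxo-2,5-dihydrofuran-3-yl)ethyl]decahydronaphthalene-1-carboxylic acid | C[C@]12CCC[C@](C)(C(=O)O)[C@@H]1CC[C@@H](CO)[C@@H]2CCC1=CCOC1=O | target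

**Step count**
Total steps: 15. Longest linear sequence: 15 steps (from 1; compounds 2, 4, 14, 22 and 25 are commercial).

**Steps most likely to fail**

Step 11 (Proposed new method). What may go wrong: γ-deprotonation of the enoate followed by 1,4-loss of HBr, intermolecular alkylation, arrest after the first ring closure, or poor facial control at C10. Fallback with known reactions, in which the two ring closures are separated and ring A is closed under Lewis-acid instead of enolate control: it sets out from 17. One equivalent of KOt-Bu at −40 °C is used only for the intramolecular Michael addition with loss of bromide, and the monocyclic acrylate 18 is isolated. Its ketone, which can enolize only towards C2, is converted with TMSOTf/Et3N into the trimethylsilyl enol ether F1. TiCl4 in CH2Cl2 at −78 °C then effects the intramolecular Mukaiyama–Michael addition of C2 to C3, and aqueous work-up returns to the route at 19.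

Step 12. What may go wrong: slow condensation at the hindered C1 carbonyl next to the quaternary C10, and elimination to an alkene instead of reduction. Fallback by Barton–McCombie deoxygenation: it sets out from 19. NaBH4 in MeOH gives the C1 alcohol F2, NaH/CS2/MeI gives the S-methyl xanthate F3, and Bu3SnH with AIBN in toluene at 110 °C removes the oxygen and returns to the route at 21.

Step 14. What may go wrong: slow transmetalation of the hindered alkylborane and base-induced decomposition of the bromobutenolide during the coupling. Fallback by olefination and double-bond isomerization: it sets out from 24. Hydroboration with 9-BBN and NaOH/H2O2 oxidation gives the primary alcohol F4, and Dess–Martin oxidation gives the aldehyde F5. Wittig reaction with 3-(triphenylphosphoranylidene)dihydrofuran-2(3H)-one gives the (E)-alkylidene lactone F6, and RhCl3·3H2O in EtOH at reflux moves the double bond into the ring and returns to the route at 27.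

**Further compounds**
F1 | step 11 | trimethylsilyl enol ether of 18 | C[C@]1(C(=C)O[Si](C)(C)C)[C@H](C(=C)C(=O)OC(C)(C)C)CC[C@@H](CO[Si](C)(C)C(C)(C)C)[C@@H]1C=C
F2 | step 12 | C1 alcohol from 19 (either C1 epimer) | C[C@]12C(O)CC[C@@H](C(=O)OC(C)(C)C)[C@@H]1CC[C@@H](CO[Si](C)(C)C(C)(C)C)[C@@H]2C=C
F3 | step 12 | S-methyl xanthate of F2 | C[C@]12C(OC(=S)SC)CC[C@@H](C(=O)OC(C)(C)C)[C@@H]1CC[C@@H](CO[Si](C)(C)C(C)(C)C)[C@@H]2C=C
F4 | step 14 | primary alcohol (C12–OH) from 24 | C[C@]12CCC[C@](C)(C(=O)OC(C)(C)C)[C@@H]1CC[C@@H](CO[Si](C)(C)C(C)(C)C)[C@@H]2CCO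
F5 | step 14 | C12 aldehyde | C[C@]12CCC[C@](C)(C(=O)OC(C)(C)C)[C@@H]1CC[C@@H](CO[Si](C)(C)C(C)(C)C)[C@@H]2CC=O
F6 | step 14 | (E)-alkylidene lactone | C[C@]12CCC[C@](C)(C(=O)OC(C)(C)C)[C@@H]1CC[C@@H](CO[Si](C)(C)C(C)(C)C)[C@@H]2C/C=C1\CCOC1=O
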